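The ratio of the first readings of complex with one exchanged in the north and north-east runs, 2.39, was about the same as the ratio of their incoming ligand, 2.41, so I took the initial rate of the first exchange as first order in c(incoming ligand).

all flasks: starting complex 0.10 M

| run | incoming ligand | leaving ligand | remark | time |
|---|---|---|---|---|
| north-east | 0.058 M | 0.20 M | run made earlier |  |
| north | 0.14 M | 0.20 M | run made earlier |  |
| east | 0.41 M | 0.20 M | run made earlier |  |
| teal | 0.150 M | 0.200 M |  | 1.5 h |
| violet | 0.0500 M | 0.200 M |  | 1.5 h |
| amber | 0.400 M | 0.200 M |  | 1.5 h |

| run | time / min | complex with one exchanged / % |
|---|---|---|
| north-east | 12.0 | 3.6 |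
| north-east | 25.0 | 6.3 |
| north-east | 40.0 | 7.9 |
| north-east | 50.0 | 8.4 |
| north-east | 60.0 | 9.0 |
| north | 12.0 | 8.6 |
| north | 25.0 | 13.3 |
| north | 40.0 | 16.4 |
| north | 50.0 | 18.4 |
| north | 60.0 | 19.0 |
| east | 5.00 | 11.6 |
| east | 10.0 | 19.7 |
| east | 20.0 | 27.4 |
| east | 30.0 | 32.9 |
| east | 60.0 | 33.8 |

(readings scatter by 0.3 percentage points)

1. which of these holds the largest part of the starting complex at the end of teal (starting complex / complex with two exchanged / complex with three exchanged / complex with one exchanged)
2. which of these holds the largest part of the starting complex at the end of violet (starting complex / complex with two exchanged / complex with three exchanged / complex with one exchanged)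
3. which of these holds the largest part of the starting complex at the end of amber (starting complex / complex with two exchanged / complex with three exchanged / complex with one exchanged)
4. final complex with one exchanged in amber, as a percentage of the starting complex charged



The north run gave 26.5 min for what I called the catch-up time, the last reading of complex with one exchanged divided by the first rate, where the first rate is the first reading over its time. The east run gave 14.6 min, which is shorter. Amber has nearly the east charge, so I scaled the east first rate by c(incoming ligand), 0.400 M against 0.41 M, and multiplied by the east catch-up time. That gave me 33.0% of complex with one exchanged for amber.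

The weak link was time: amber runs 90 min, longer than the last east reading at 60.0 min. Between 30.0 min and 60.0 min the east run gained 0.9 percentage points, so I read its curve as near the top there. I therefore kept 33.0% as the top of the amber curve, and left the end of amber free to lie below it.

The forecast put starting complex first in teal, starting complex in violet and starting complex in amber, and gave 32.5% for complex with one exchanged in amber, close to my number, reasoning that “Amber is almost the east run, continued to 90 min”.

The amber flask gave 30.9%, below both numbers, with complex with one exchanged largest of the asked forms. Of the asked forms, teal also ended with complex with one exchanged largest, and violet with starting complex.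

    2 starting complex → homo dimer (k = 0.210 M⁻¹ min⁻¹)
    starting complex + incoming ligand ⇌ leaving ligand + complex with one exchanged (K = 16.0, k = 0.0690 M⁻¹ min⁻¹)
    leaving ligand + complex with one exchanged → side product (k = 0.00390 M⁻¹ min⁻¹)
    complex with two exchanged + incoming ligand ⇌ leaving ligand + complex with three exchanged (K = 1.80, k = 0.00700 M⁻¹ min⁻¹)
    complex with one exchanged + incoming ligand ⇌ leaving ligand + complex with two exchanged (K = 1.80, k = 0.0250 M⁻¹ min⁻¹)

In amber, complex with one exchanged stood at 34.3% after 0.750 h, and at 1.50 h it was made more slowly than it was used up, each step taken net, the ratio being 0.423. The neighbouring flask is amber with 0.16 M of incoming ligand. The north first rate, scaled to that charge and multiplied by the north catch-up time of 26.5 min, gives 21.7%, and that flask gave 22.4%.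

The earlier runs and the new flask were computed with constants of no real substance; scatter was added.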